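66.7 % of the starting material charged was the number I sent you for the hot flasks. I called it the hot ceiling: [reagent] at the start over the sum of [starting material] and [reagent] at the start, which is the target share I expected once a hot flask had used up its reagent.

| flask | starting material | reagent | temperature | remark | time |
|---|---|---|---|---|---|
| teal | 0.029 M | 0.118 M | 35 °C | run made earlier |  |
| blue | 0.12 M | 0.118 M | 68 °C | run made earlier |  |
| amber | 0.059 M | 0.18 M | 35 °C | run made earlier |  |
| Tuesday's | 0.059 M | 0.118 M | 40 °C |  | 2.0 h |
| Monday's | 0.059 M | 0.118 M | 20 °C |  | 2.0 h |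
| Thursday's | 0.059 M | 0.118 M | 80 °C |  | 2.0 h |
| Saturday's | 0.059 M | 0.118 M | 60 °C |  | 2.0 h |

| run | time / min | target / % | starting material / % |
|---|---|---|---|
| teal | 10.0 | 43.7 | 54.3 |
| teal | 25.0 | 65.7 | 35.2 |
| teal | 50.0 | 80.6 | 21.8 |
| teal | 80.0 | 84.9 | 16.0 |
| blue | 2.50 | 43.0 | 58.2 |
| blue | 6.00 | 49.6 | 49.9 |
| blue | 12.0 | 49.3 | 49.0 |
| blue | 20.0 | 50.9 | 48.5 |
| amber | 20.0 | 69.6 | 29.0 |
| amber | 40.0 | 79.9 | 22.5 |
| amber | 50.0 | 81.7 | 18.3 |
| amber | 80.0 | 84.7 | 13.4 |

(standard deviation of a reading: 1 percentage point)

- the best flask by amount of target, in percent of the starting material charged; "all alike" if 1.5 percentage points covers them all (Tuesday's / Monday's / Thursday's / Saturday's / all alike)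
- amount of target at the end, in percent of the starting material charged, Tuesday's
- amount of target at the end, in percent of the starting material charged, Monday's
- amount of target at the end, in percent of the starting material charged, Thursday's
- amount of target at the end, in percent of the starting material charged, Saturday's

You asked for something quick and offered your hunch, so I began with the blue run, where target read 49.6 % at 6.00 min and 50.9 % at 20.0 min. That target came to 0.0611 M against 0.118 M of reagent charged, and target and starting material together still read 99.4 %. So I supposed that reagent was the limiting reagent and also went a second way, in pairs, with a constant like that of the target step. That supposition gives the ratio above, and for blue it gives 49.6 %; I chose the rule from this run, so this is no check. The amber run at 35 °C read 84.7 %, above its ratio of 75.3 %, so I expected Saturday's and Thursday's near the ceiling and cooler flasks above it, given time.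

The forecast, your hunch written down, named Monday's as best, with 81 % there, 79.5 % for Tuesday's, 69 % for Saturday's and 60 % for Thursday's. Its ground was: “I therefore read this as a reversible, exothermic reaction.” Where it had equilibrium, I had a reagent budget.

Tuesday's came out best at 81.3 %, with Saturday's at 72.1 %, Monday's at 70.7 % and Thursday's at 63.5 %.

    starting material + reagent → target + released group (k = 0.00570 M⁻¹ s⁻¹, Ea = 52.0 kJ mol⁻¹)
    2 reagent → homo dimer (k = 0.00260 M⁻¹ s⁻¹, Ea = 65.0 kJ mol⁻¹)
    reagent ⇌ dormant form (K = 1.00, k = 0.00260 s⁻¹, Ea = 92.0 kJ mol⁻¹, ΔH = −64.0 kJ mol⁻¹)
    (constants at 20 °C)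

The constants of the target step and the homo dimer step stood alike at 70.6 °C. Saturday's, below that temperature, ended above the ceiling and Thursday's, above it, ended below, with reagent at 0 % and 0 %. Monday's at 2.00 h still held free reagent at 14.8 % of its charge and dormant form at 0.0181 M, and it reached 96.5 % after 20.0 h. The neighbour of Tuesday's, at 40 °C with 0.029 M of reagent, had the same ratio at 33.0 % and, with 0.240 % of its reagent left, gave 38.1 %.

The runs come from a simulation from invented constants, noise included.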